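## The problem

The target **20** is a daucane-type hydroazulene. Numbering used throughout: ring A (cyclopentane) is C1 (angular methyl), C2, C3, C4 (hydroxyl, isopropyl), C5 (H); ring B (cycloheptene) is C1, C5, C6 (salicylate), C7, C8 (methyl), C9, C10, with the alkene at C8=C9. The rings are trans-fused (1β-methyl, 5α-H), the C4 hydroxyl is β and the C6 ester oxygen α, i.e. (1R,4R,5S,6S). Three neighbouring congested carbons, C4–C5–C1, two of them fully substituted, have to be joined. Only C4 corresponds to a stereocentre that can be bought, so it must set the others. C4 can set C1 and C5 if it sits on the tether in the step that closes ring A, and its hydroxyl, 1,3 to C6, can direct a reduction at C6. C5 lies next to C6 and is set by protonation once C6 is a ketone. The fragile elements are the tertiary alcohol (β to a C6 carbonyl it can dehydrate or undergo retro-aldol cleavage), the C8=C9 alkene (β,γ to C6, prone to move into conjugation) and the phenolic ester, which must come last. The enabling feature is that C5, C6 (oxygenated), C7, C8 (methyl) and C9 of ring B are the five carbons of a 5-methyl-3-oxidopyrylium, C1=C10 is a 1,1-disubstituted alkene carrying the angular methyl, and C2–C3–C4 is a three-atom tether between them.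

## Retrosynthesis

**Ester.** The acyl–oxygen bond at C6 is cut first, giving diol **18** and the salicyloyl donor **19**. The salicylate would not survive hydride or electron-transfer reagents, so it cannot be carried earlier. The forward step must acylate the hindered secondary C6 hydroxyl beside the free tertiary C4 hydroxyl and deliver a free phenol; opening of benzodioxinone **19** by the C6 alkoxide does both without a protecting group.

**C6 carbinol.** The C6–H bond is removed to give β-hydroxy ketone **17**, and the hydroxyl is masked as silyl ether **16**. A ketone at C6 is preferred to any direct C–O bond formation because the C4 hydroxyl can then deliver hydride to the β face and give the 4β,6α pattern. The forward reduction must be internally directed and mild enough to leave the β,γ-alkene and the aldol-type array intact.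

**Oxygen bridge.** In **16** the C5–H bond and one C7–H bond are replaced by an oxygen joining C5 and C9, with the alkene moved to C7=C8; this is enone **15**. Both C–O bonds of the bridge are activated by the enone (C5–O is α to the ketone, C9–O is vinylogous), so one reductant can remove them. This cut is chosen over aldol or metathesis closures of ring B because it exposes an 8-oxabicyclo[3.2.1]octenone. The forward step must cleave both bonds and protonate C7 (not C9) and the α face of C5.

**Key disconnection.** Cutting C1–C5 and C9–C10 of **15** gives ylide **14**, made in the flask from acetate **13**. Two rings, two C–C bonds and three stereocentres (C1, C5, C9) fall away at once, leaving a monocyclic precursor with C4 as its only stereocentre. Cutting ring A alone (C4–C5 or C1–C2) would leave the C1 quaternary centre to be set by a separate asymmetric step. The forward cycloaddition must choose the pyrylium face that puts the C4 oxygen on the C6 side.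

**Pyranone.** Acetate **13** comes from hemiacetal **12**, and **12** is the oxidative ring-expansion product of furyl carbinol **11**; the furan 4-methyl becomes the pyranone 5-methyl (C8). Carbinol **11** is simplified to ketone **10** and its free alcohol **9**. The carbinol and anomeric centres need no control because both become trigonal in **14**.

**Furan–C5 bond.** Cutting between the furan and the carbonyl carbon of **9** gives furyllithium **8** (from **7**) and dioxolanone **6**. The dioxolanone acts as acyl donor and releases the tertiary hydroxyl in the same operation; it has no α-hydrogen, so C4 cannot racemise.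

**C3–C4 bond.** Dioxolanone **6** is cut to enolate **5** (from **2**) and iodide **4** (from bromide **3**). Acetal **2** derives from hydroxy acid **1**, whose stereocentre is stored in the acetal carbon and regenerated at C4 with retention. This is preferred to an asymmetric addition to a ketone because the two alkyl groups on C4 (isopropyl, homoallyl) are too alike for reliable face discrimination.

## Roads not taken

**Alternative 1:** The angular methyl is introduced last. Cyclopropane-fused diol **A1** (C15 bridging C1 and C5) is cut at C1–C15 and C5–C15 to give dienediol **A2** with a tetrasubstituted C1=C5 alkene. Forward, Et2Zn/CH2I2 would transfer a methylene to this alkene syn to the C4 hydroxyl (directed Simmons–Smith reaction), and reductive cleavage of C5–C15 would leave the methyl on C1 and a hydrogen on C5.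
- Merits: no oxygen bridge has to be excised, **A2** has only two stereocentres, and hydroxyl-directed cyclopropanation is probably more dependable in its facial outcome than the face selection required of **14**.
- Weak points: for both allylic hydroxyls to direct to the β face, C6 must carry the β-hydroxyl, opposite to the target, so the ester would need to be installed with inversion at a hindered carbinol. The ring opening must break C5–C15 and not C1–C15 and place hydrogen on the α face of C5; hydrogenolysis offers no such control and endangers the C8=C9 alkene, and a dissolving-metal opening requires prior oxidation at C6 and a second C6 reduction.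
- Comparison: this road spends several late steps on one carbon, whereas the chosen plan brings the methyl in on the alkene and sets C1 in the ring-forming step. Against that, the chosen plan must accept a less certain face selection and the SmI2 excision.

**Alternative 2:** Ring A is closed at the carbinol carbon. Ketone **A3** is cut at C4–C5 to give monocyclic diazo ketone **A4**. Forward, loss of N2 from **A4** under Rh2(OAc)4 catalysis and insertion of C5 into the tertiary, oxygen-activated C4–H bond would form the five-membered ring with retention at C4.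
- Merits: **A3** is the tert-butyldimethylsilyl analogue of **16**, so the endgame is the same but no bridge has to be removed. C4 originates from a secondary carbinol, which is easier to make than the quaternary carbinol carbon of **6**. In these respects this road is shorter after its key step.
- Weak points: the diazo group must be placed at C5, the neopentyl α-carbon, whereas enolisation and diazo transfer favour the allylic, unhindered C7. C1 and C4 of **A4** are 1,4-remote and need two independent asymmetric operations. The ring B alkene and other C–H bonds offer competing carbene pathways.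
- Comparison: the chosen plan derives C1 and C5 from C4 in the step that forms both rings, and its regiochemistry is fixed by the tether; it pays with the bridge excision.

**Alternative 3:** Ring B is made by a (4+3) cycloaddition. Ketone **A5** is cut at C6–C7 and C9–C10 to give ring A siloxydiene **A6** and the 2-oxidoallyl cation **A8**, generated from 1,3-dibromopropan-2-one **A7** with Zn–Cu couple.
- Merits: ring B and two C–C bonds form in one convergent step, and C6 arrives at the alcohol oxidation level with the target configuration, so no directed reduction is needed.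
- Weak points: **A5** lacks both the C8 methyl and the angular methyl. The first needs addition to the C8 ketone and a regioselective dehydration; the second needs the whole cyclopropanation and opening sequence of Alternative 1 on the C1=C5 alkene. The unsubstituted cation **A8** is a poor partner for dienes other than furans and cyclopentadiene and may simply alkylate the silyl enol ether terminus. The siloxy group of **A6** sits either inside the diene or against the quaternary C4.
- Comparison: this is the longest road; the chosen plan carries both methyl groups into its cycloaddition.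

Key step: step 9

Remark (assumption): metalation of 3-methylfuran with a hindered alkyllithium is taken to occur mainly at C5, the α-position remote from the methyl group; any isomer from C2 metalation would be removed at ketone **9**.

Remark (assumption): the carbinol centre of **11** and the two ring sp3 centres of **12** and **13** are carried as mixtures, since all become trigonal in **14**.

## Route

Step 1
Reactants: 1 (2R)-2-hydroxy-3-methylbutanoic acid
Product: 2 (2R,5R)-2-tert-butyl-5-(propan-2-yl)-1,3-dioxolan-4-one (cis)
Conditions: t-BuCHO, TsOH·H2O (cat.), H2SO4 (cat.), pentane, reflux, Dean–Stark; recrystallisation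
Reagents that add atoms: 2,2-dimethylpropanal, CC(C)(C)C=O
Why: Acid-catalysed acetalisation of the α-hydroxy acid with water removal; the cis-dioxolanone is the thermodynamic isomer and is purified by crystallisation, so the acetal carbon stores the chirality of 1 for step 3.

Step 2
Reactants: 3 4-bromo-2-methylbut-1-ene
Product: 4 4-iodo-2-methylbut-1-ene
Conditions: NaI, acetone, reflux
Reagents that add atoms: sodium iodide, [Na+].[I-]
Why: Finkelstein halide exchange (SN2) driven by precipitation of NaBr; the iodide is the better electrophile for the hindered enolate of step 3.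

Step 3
Reactants: 2 (2R,5R)-2-tert-butyl-5-(propan-2-yl)-1,3-dioxolan-4-one; 4 4-iodo-2-methylbut-1-ene
Product: 6 (2R,5R)-2-tert-butyl-5-(3-methylbut-3-en-1-yl)-5-(propan-2-yl)-1,3-dioxolan-4-one, via lithium enolate 5 (not isolated)
Conditions: LiN(i-Pr)2, THF, −78 °C; then 4, DMPU, −78 → −30 °C
Reagents that add atoms: none
Why: Seebach alkylation with self-regeneration of the stereocentre: the acetal tert-butyl group shields one face of enolate 5, so the iodide enters trans to it and takes the place of the former hydrogen (net retention at the future C4).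

Step 4
Reactants: 6 (2R,5R)-2-tert-butyl-5-(3-methylbut-3-en-1-yl)-5-(propan-2-yl)-1,3-dioxolan-4-one; 7 3-methylfuran
Product: 9 (2R)-2-hydroxy-5-methyl-1-(4-methylfuran-2-yl)-2-(propan-2-yl)hex-5-en-1-one, via (4-methylfuran-2-yl)lithium 8 (not isolated)
Conditions: 7, t-BuLi, THF, −78 → −20 °C; then 6, −78 °C; aq. NH4Cl
Reagents that add atoms: none
Why: Kinetic α-lithiation of the furan at the unhindered C5 gives 8, which adds to the lactone carbonyl (acyl substitution of a dioxolanone by an organolithium); collapse of the hemiketal on work-up releases the aldehyde of the acetal and the tertiary hydroxyl. Dioxolanone 6 has no α-hydrogen, so neither enolisation nor racemisation of C4 can occur.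

Step 5
Reactants: 9 (2R)-2-hydroxy-5-methyl-1-(4-methylfuran-2-yl)-2-(propan-2-yl)hex-5-en-1-one
Product: 10 (2R)-5-methyl-1-(4-methylfuran-2-yl)-2-(propan-2-yl)-2-[(triethylsilyl)oxy]hex-5-en-1-one
Conditions: Et3SiOTf, 2,6-lutidine, CH2Cl2, −78 → 0 °C
Reagents that add atoms: triethylsilyl trifluoromethanesulfonate, CC[Si](CC)(CC)OS(=O)(=O)C(F)(F)F
Why: Silyl triflate silylation of a hindered tertiary alcohol; the ether prevents ketalisation onto the pyranone in steps 7–8 and later shields the β face around C5.

Step 6
Reactants: 10 (2R)-5-methyl-1-(4-methylfuran-2-yl)-2-(propan-2-yl)-2-[(triethylsilyl)oxy]hex-5-en-1-one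
Product: 11 (1RS,2R)-5-methyl-1-(4-methylfuran-2-yl)-2-(propan-2-yl)-2-[(triethylsilyl)oxy]hex-5-en-1-ol
Conditions: i-Bu2AlH, CH2Cl2, −78 °C; aq. potassium sodium tartrate
Reagents that add atoms: none
Why: Hydride reduction of the furyl ketone; the aluminium alkoxide at −78 °C does not trigger 1,2-silyl migration from the tertiary oxygen, and both carbinol epimers are usable.

Step 7
Reactants: 11 (1RS,2R)-5-methyl-1-(4-methylfuran-2-yl)-2-(propan-2-yl)-2-[(triethylsilyl)oxy]hex-5-en-1-ol
Product: 12 2-[(3R)-2,6-dimethyl-3-[(triethylsilyl)oxy]hept-6-en-3-yl]-6-hydroxy-5-methyl-2H-pyran-3(6H)-one (mixture at C2 and C6)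
Conditions: NBS, NaHCO3, NaOAc, THF–H2O (4:1), 0 °C
Reagents that add atoms: water, O
Why: Achmatowicz rearrangement: bromonium-induced hydration of the furan, opening to the ene-dione and closure of the carbinol oxygen onto the aldehyde. The electron-rich furan reacts far faster than the 1,1-disubstituted alkene, and the buffer protects the silyl ether.

Step 8
Reactants: 12 2-[(3R)-2,6-dimethyl-3-[(triethylsilyl)oxy]hept-6-en-3-yl]-6-hydroxy-5-methyl-2H-pyran-3(6H)-one
Product: 13 6-acetoxy-2-[(3R)-2,6-dimethyl-3-[(triethylsilyl)oxy]hept-6-en-3-yl]-5-methyl-2H-pyran-3(6H)-one (mixture at C2 and C6)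
Conditions: Ac2O, pyridine, DMAP (cat.), CH2Cl2, 0 °C
Reagents that add atoms: acetic anhydride, CC(=O)OC(C)=O
Why: Acylation of the anomeric hemiacetal hydroxyl, the only free hydroxyl, installs the leaving group needed for ylide formation.

Step 9
Reactants: 13 6-acetoxy-2-[(3R)-2,6-dimethyl-3-[(triethylsilyl)oxy]hept-6-en-3-yl]-5-methyl-2H-pyran-3(6H)-one
Product: 15 (1S,2R,5R,7S)-5,8-dimethyl-2-(propan-2-yl)-2-[(triethylsilyl)oxy]-11-oxatricyclo[5.3.1.0^{1,5}]undec-8-en-10-one, via oxidopyrylium ylide 14 (not isolated)
Conditions: Et3N, MeCN, 60 °C
Reagents that add atoms: none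
Why: Et3N removes the proton at C2 of pyranone 13 (future C5) and acetate leaves from the anomeric carbon, giving the 3-oxidopyrylium 14, a cyclic carbonyl ylide whose termini are the two carbons flanking the ring oxygen (future C5 and C9). The tethered 1,1-disubstituted alkene adds suprafacially across these termini in a concerted but asynchronous (5+2) cycloaddition, C9–C10 forming ahead of the crowded C1–C5 bond; the closest known reaction type is the intramolecular oxidopyrylium–alkene cycloaddition of acetoxypyranones carrying a pent-4-enyl chain, an established entry to hydroazulenes. Ring A closes by C1–C5 bond formation through the three-atom tether C2–C3–C4 (five-membered ring annulated at the ylide terminus), and ring B closes as the seven-membered carbocycle made of the five pyrylium carbons plus C1 and C10, spanned by the former ring oxygen. C5 and C9 are tied to each other by the oxygen bridge, and C1 is fixed relative to them because the short tether can reach only the exo position, so C2 ends syn and the C1 methyl anti to the bridge. The absolute sense of all three new centres is set by C4 through the choice of pyrylium face: the transition state needed has the silyloxy group on the oxido (C6) side and the isopropyl group on the ring-oxygen side of the pyrylium plane. This arrangement should be preferred because it keeps the branched isopropyl group out of allylic 1,3-strain with the C6 oxido oxygen and places the slimmer oxygen substituent, not isopropyl, cis-1,3 to the C1 methyl on the forming cyclopentane. Regiochemistry is dictated by the tether, and the fully substituted C4 favours the folded conformer (Thorpe–Ingold effect), so cyclisation should outrun dimerisation of 14.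

Step 10
Reactants: 15 (1S,2R,5R,7S)-5,8-dimethyl-2-(propan-2-yl)-2-[(triethylsilyl)oxy]-11-oxatricyclo[5.3.1.0^{1,5}]undec-8-en-10-one
Product: 16 (3R,3aR,8aR)-6,8a-dimethyl-3-(propan-2-yl)-3-[(triethylsilyl)oxy]-2,3,3a,5,8,8a-hexahydroazulen-4(1H)-one
Conditions: SmI2 (5 equiv), THF–MeOH, −78 → 0 °C
Reagents that add atoms: none
Why: Both bridge C–O bonds lie parallel to the enone π system, so two successive two-electron reductions expel the C5 oxygen (reductive cleavage of an α-alkoxy ketone) and the C9 oxygen (its vinylogous counterpart, as in reductions of γ-oxygenated enones). Kinetic protonation of the dienolate at C7 leaves the C8=C9 alkene, and C5 is protonated on the α face, from which the oxygen departed and which is anti to the C1 methyl and the C4 silyloxy group, giving the trans ring fusion.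

Step 11
Reactants: 16 (3R,3aR,8aR)-6,8a-dimethyl-3-(propan-2-yl)-3-[(triethylsilyl)oxy]-2,3,3a,5,8,8a-hexahydroazulen-4(1H)-one
Product: 17 (3R,3aR,8aR)-3-hydroxy-6,8a-dimethyl-3-(propan-2-yl)-2,3,3a,5,8,8a-hexahydroazulen-4(1H)-one
Conditions: HF·pyridine, pyridine, THF, 0 °C → rt
Reagents that add atoms: none
Why: Fluoride cleavage of the tertiary triethylsilyl ether under buffered, weakly acidic conditions, chosen over basic fluoride so that the β-hydroxy ketone does not undergo retro-aldol cleavage, dehydration, C5 epimerisation or alkene migration.

Step 12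
Reactants: 17 (3R,3aR,8aR)-3-hydroxy-6,8a-dimethyl-3-(propan-2-yl)-2,3,3a,5,8,8a-hexahydroazulen-4(1H)-one
Product: 18 (3R,3aS,4S,8aR)-6,8a-dimethyl-3-(propan-2-yl)-1,2,3,3a,4,5,8,8a-octahydroazulene-3,4-diol
Conditions: Me4NBH(OAc)3, MeCN–AcOH, −30 → 0 °C
Reagents that add atoms: none
Why: Evans–Saksena directed reduction: the C4 hydroxyl exchanges an acetate on boron and hydride is delivered intramolecularly through a six-membered transition state to the β face of C6, giving the anti (4β,6α) diol. The C4 oxygen and C6 are cis on ring A in the trans-fused ketone, so this delivery is geometrically feasible.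

Step 13
Reactants: 18 (3R,3aS,4S,8aR)-6,8a-dimethyl-3-(propan-2-yl)-1,2,3,3a,4,5,8,8a-octahydroazulene-3,4-diol; 19 2,2-dimethyl-4H-1,3-benzodioxin-4-one
Product: 20 (3R,3aS,4S,8aR)-3-hydroxy-6,8a-dimethyl-3-(propan-2-yl)-1,2,3,3a,4,5,8,8a-octahydroazulen-4-yl 2-hydroxybenzoate
Conditions: NaN(SiMe3)2, THF, 0 °C; then 19, 0 °C → rt; aq. NH4Cl
Reagents that add atoms: none
Why: Acylation by alkoxide opening of the benzodioxinone: the secondary C6 alkoxide attacks the carbonyl and the hemiketal collapses to the salicylate and acetone, releasing the phenol directly. The tertiary C4 hydroxyl is too hindered to compete, and no stereocentre is touched.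

## Compound list

1 | (2R)-2-hydroxy-3-methylbutanoic acid | CC(C)[C@@H](O)C(O)=O | starting material
2 | (2R,5R)-2-tert-butyl-5-(propan-2-yl)-1,3-dioxolan-4-one | CC(C)[C@H]1O[C@@H](C(C)(C)C)OC1=O | intermediate
3 | 4-bromo-2-methylbut-1-ene | CC(=C)CCBr | starting material
4 | 4-iodo-2-methylbut-1-ene | CC(=C)CCI | intermediate
5 | lithium (2R)-2-tert-butyl-5-(propan-2-yl)-1,3-dioxol-4-olate | CC(C)C1=C([O-])O[C@H](C(C)(C)C)O1.[Li+] | intermediate (not isolated)
6 | (2R,5R)-2-tert-butyl-5-(3-methylbut-3-en-1-yl)-5-(propan-2-yl)-1,3-dioxolan-4-one | CC(C)[C@@]1(CCC(C)=C)O[C@@H](C(C)(C)C)OC1=O | intermediate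
7 | 3-methylfuran | Cc1ccoc1 | starting material
8 | (4-methylfuran-2-yl)lithium | [Li]c1cc(C)co1 | intermediate (not isolated)
9 | (2R)-2-hydroxy-5-methyl-1-(4-methylfuran-2-yl)-2-(propan-2-yl)hex-5-en-1-one | CC(C)[C@](O)(CCC(C)=C)C(=O)c1cc(C)co1 | intermediate
10 | (2R)-5-methyl-1-(4-methylfuran-2-yl)-2-(propan-2-yl)-2-[(triethylsilyl)oxy]hex-5-en-1-one | CC(C)[C@](O[Si](CC)(CC)CC)(CCC(C)=C)C(=O)c1cc(C)co1 | intermediate
11 | (1RS,2R)-5-methyl-1-(4-methylfuran-2-yl)-2-(propan-2-yl)-2-[(triethylsilyl)oxy]hex-5-en-1-ol | CC(C)[C@](O[Si](CC)(CC)CC)(CCC(C)=C)C(O)c1cc(C)co1 | intermediate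
12 | 2-[(3R)-2,6-dimethyl-3-[(triethylsilyl)oxy]hept-6-en-3-yl]-6-hydroxy-5-methyl-2H-pyran-3(6H)-one | CC1=CC(=O)C(OC1O)[C@](O[Si](CC)(CC)CC)(C(C)C)CCC(C)=C | intermediate
13 | 6-acetoxy-2-[(3R)-2,6-dimethyl-3-[(triethylsilyl)oxy]hept-6-en-3-yl]-5-methyl-2H-pyran-3(6H)-one | CC1=CC(=O)C(OC1OC(C)=O)[C@](O[Si](CC)(CC)CC)(C(C)C)CCC(C)=C | intermediate
14 | 2-[(3R)-2,6-dimethyl-3-[(triethylsilyl)oxy]hept-6-en-3-yl]-5-methylpyrylium-3-olate | CC1=CC([O-])=C([O+]=C1)[C@](O[Si](CC)(CC)CC)(C(C)C)CCC(C)=C | intermediate (not isolated)
15 | (1S,2R,5R,7S)-5,8-dimethyl-2-(propan-2-yl)-2-[(triethylsilyl)oxy]-11-oxatricyclo[5.3.1.0^{1,5}]undec-8-en-10-one | CC1=CC(=O)[C@]23O[C@H]1C[C@@]2(C)CC[C@@]3(O[Si](CC)(CC)CC)C(C)C | intermediate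
16 | (3R,3aR,8aR)-6,8a-dimethyl-3-(propan-2-yl)-3-[(triethylsilyl)oxy]-2,3,3a,5,8,8a-hexahydroazulen-4(1H)-one | CC1=CC[C@@]2(C)CC[C@@](O[Si](CC)(CC)CC)(C(C)C)[C@@H]2C(=O)C1 | intermediate
17 | (3R,3aR,8aR)-3-hydroxy-6,8a-dimethyl-3-(propan-2-yl)-2,3,3a,5,8,8a-hexahydroazulen-4(1H)-one | CC1=CC[C@@]2(C)CC[C@@](O)(C(C)C)[C@@H]2C(=O)C1 | intermediate
18 | (3R,3aS,4S,8aR)-6,8a-dimethyl-3-(propan-2-yl)-1,2,3,3a,4,5,8,8a-octahydroazulene-3,4-diol | CC1=CC[C@@]2(C)CC[C@@](O)(C(C)C)[C@@H]2[C@@H](O)C1 | intermediate
19 | 2,2-dimethyl-4H-1,3-benzodioxin-4-one | CC1(C)OC(=O)c2ccccc2O1 | starting material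
20 | (3R,3aS,4S,8aR)-3-hydroxy-6,8a-dimethyl-3-(propan-2-yl)-1,2,3,3a,4,5,8,8a-octahydroazulen-4-yl 2-hydroxybenzoate | CC1=CC[C@@]2(C)CC[C@@](O)(C(C)C)[C@@H]2[C@@H](OC(=O)c2ccccc2O)C1 | target

## Step count and least certain steps

Total step count: 13. Longest linear sequence: 12 steps (1 → 20 through steps 1 and 3–13; step 2 is a side branch).

**Step 9 (key step).** The cycloaddition may show poor facial selectivity with respect to C4, adding through the conformer that turns isopropyl toward the oxido carbon. Ylide formation at the hindered C2–H may also be slow, so that dimerisation of the ylide competes. The fallback sets out from **13** and returns at **15**; it replaces the steric bias by a hydrogen bond. HF·pyridine removes the silyl group to give 6-acetoxy-2-[(3R)-3-hydroxy-2,6-dimethylhept-6-en-3-yl]-5-methyl-2H-pyran-3(6H)-one F1. Et3N in MeCN then generates 2-[(3R)-3-hydroxy-2,6-dimethylhept-6-en-3-yl]-5-methylpyrylium-3-olate F2, in which an O–H···O hydrogen bond to the oxido oxygen holds the C4 oxygen in the pyrylium plane on the C6 side. Cycloaddition gives (1S,2R,5R,7S)-2-hydroxy-5,8-dimethyl-2-(propan-2-yl)-11-oxatricyclo[5.3.1.0^{1,5}]undec-8-en-10-one F3, and Et3SiOTf/2,6-lutidine converts it into **15**.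

**Step 10.** The second, vinylogous C–O cleavage may lag behind plain conjugate reduction of the intermediate enone. The β,γ-alkene may drift into conjugation, or C5 may be protonated from the β face to give the cis-fused ketone. The fallback sets out from **15** and returns at **16**, dividing the excision into two known operations. SmI2 limited to about two equivalents (THF–MeOH, −78 °C) cleaves only the α C–O bond and gives (3R,3aR,7S,8aR)-7-hydroxy-6,8a-dimethyl-3-(propan-2-yl)-3-[(triethylsilyl)oxy]-2,3,3a,7,8,8a-hexahydroazulen-4(1H)-one F4. Ac2O/DMAP gives the corresponding (3R,3aR,7S,8aR)-7-acetoxy enone F5. A second SmI2 treatment then expels acetate from the γ-position and, after kinetic α-protonation, delivers **16**.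

**Step 4.** Metalation of **7** may not be regioselective (deprotonation next to the methyl group), and the aldehyde liberated from the acetal may consume **8**. The fallback keeps electrophile **6** and returns at **9**, but makes **8** regiospecifically by halogen–lithium exchange. Commercial 3-methylfuran-2-carboxylic acid F6 is brominated (Br2, AcOH) to 5-bromo-3-methylfuran-2-carboxylic acid F7. Decarboxylation (copper powder, quinoline, heat) gives 2-bromo-4-methylfuran F8, and n-BuLi (THF, −78 °C) gives **8**, which is added to **6** as in the route.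

**Step 3.** The basic, hindered enolate may cause E2 elimination of iodide **4** to the diene, or may decompose before the slow alkylation is complete. The fallback sets out from **2** (through **5**) and returns at **6**, replacing alkylation by conjugate addition. Michael addition of **5** to but-3-en-2-one, again trans to the tert-butyl group, gives (2R,5R)-2-tert-butyl-5-(3-oxobutyl)-5-(propan-2-yl)-1,3-dioxolan-4-one F9. Wittig methylenation (Ph3P=CH2, THF, 0 °C), which leaves the lactone untouched, gives **6**.

**Step 12 (with step 11).** The free β-hydroxy ketone **17** may lose the tertiary hydroxyl by elimination or retro-aldol cleavage, the alkene may migrate in the acidic medium, or hydride delivery may escape direction by the hindered tertiary hydroxyl. The fallback sets out from **16** and returns at **20**; it avoids **17** and sets C6 by inversion. LiBH(s-Bu)3 should attack the α face, opposite the C4 silyloxy group, and give (3R,3aS,4R,8aR)-6,8a-dimethyl-3-(propan-2-yl)-3-[(triethylsilyl)oxy]-1,2,3,3a,4,5,8,8a-octahydroazulen-4-ol F10. Mitsunobu esterification with 2-hydroxybenzoic acid (PPh3, diisopropyl azodicarboxylate) inverts C6 and gives (3R,3aS,4S,8aR)-6,8a-dimethyl-3-(propan-2-yl)-3-[(triethylsilyl)oxy]-1,2,3,3a,4,5,8,8a-octahydroazulen-4-yl 2-hydroxybenzoate F11. HF·pyridine then gives **20**.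

**Step 13.** Acylation of the hindered C6 alkoxide may be slow, leaving time for base-induced side reactions of the product phenoxide ester. The fallback sets out from **18** and returns at **20**, using a neutral acyl chloride acylation. 2-Acetoxybenzoyl chloride, pyridine and DMAP give (3R,3aS,4S,8aR)-3-hydroxy-6,8a-dimethyl-3-(propan-2-yl)-1,2,3,3a,4,5,8,8a-octahydroazulen-4-yl 2-(acetyloxy)benzoate F12. Brief ammonolysis (NH3, MeOH, 0 °C) removes the far more labile aryl acetate and gives **20**.

## Further compounds

F1 | step 9 | 6-acetoxy-2-[(3R)-3-hydroxy-2,6-dimethylhept-6-en-3-yl]-5-methyl-2H-pyran-3(6H)-one | CC1=CC(=O)C(OC1OC(C)=O)[C@](O)(C(C)C)CCC(C)=C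
F2 | step 9 | 2-[(3R)-3-hydroxy-2,6-dimethylhept-6-en-3-yl]-5-methylpyrylium-3-olate | CC1=CC([O-])=C([O+]=C1)[C@](O)(C(C)C)CCC(C)=C
F3 | step 9 | (1S,2R,5R,7S)-2-hydroxy-5,8-dimethyl-2-(propan-2-yl)-11-oxatricyclo[5.3.1.0^{1,5}]undec-8-en-10-one | CC1=CC(=O)[C@]23O[C@H]1C[C@@]2(C)CC[C@@]3(O)C(C)C
F4 | step 10 | (3R,3aR,7S,8aR)-7-hydroxy-6,8a-dimethyl-3-(propan-2-yl)-3-[(triethylsilyl)oxy]-2,3,3a,7,8,8a-hexahydroazulen-4(1H)-one | CC1=CC(=O)[C@H]2[C@](O[Si](CC)(CC)CC)(C(C)C)CC[C@]2(C)C[C@@H]1O
F5 | step 10 | (3R,3aR,7S,8aR)-7-acetoxy-6,8a-dimethyl-3-(propan-2-yl)-3-[(triethylsilyl)oxy]-2,3,3a,7,8,8a-hexahydroazulen-4(1H)-one | CC1=CC(=O)[C@H]2[C@](O[Si](CC)(CC)CC)(C(C)C)CC[C@]2(C)C[C@@H]1OC(C)=O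
F6 | step 4 | 3-methylfuran-2-carboxylic acid | Cc1ccoc1C(O)=O
F7 | step 4 | 5-bromo-3-methylfuran-2-carboxylic acid | Cc1cc(Br)oc1C(O)=O
F8 | step 4 | 2-bromo-4-methylfuran | Cc1coc(Br)c1
F9 | step 3 | (2R,5R)-2-tert-butyl-5-(3-oxobutyl)-5-(propan-2-yl)-1,3-dioxolan-4-one | CC(C)[C@@]1(CCC(C)=O)O[C@@H](C(C)(C)C)OC1=O
F10 | step 12 | (3R,3aS,4R,8aR)-6,8a-dimethyl-3-(propan-2-yl)-3-[(triethylsilyl)oxy]-1,2,3,3a,4,5,8,8a-octahydroazulen-4-ol | CC1=CC[C@@]2(C)CC[C@@](O[Si](CC)(CC)CC)(C(C)C)[C@@H]2[C@H](O)C1
F11 | step 12 | (3R,3aS,4S,8aR)-6,8a-dimethyl-3-(propan-2-yl)-3-[(triethylsilyl)oxy]-1,2,3,3a,4,5,8,8a-octahydroazulen-4-yl 2-hydroxybenzoate | CC1=CC[C@@]2(C)CC[C@@](O[Si](CC)(CC)CC)(C(C)C)[C@@H]2[C@@H](OC(=O)c2ccccc2O)C1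
F12 | step 13 | (3R,3aS,4S,8aR)-3-hydroxy-6,8a-dimethyl-3-(propan-2-yl)-1,2,3,3a,4,5,8,8a-octahydroazulen-4-yl 2-(acetyloxy)benzoate | CC1=CC[C@@]2(C)CC[C@@](O)(C(C)C)[C@@H]2[C@@H](OC(=O)c2ccccc2OC(C)=O)C1
A1 | alternative 1 | cyclopropane-fused hydroazulenediol (C15 bridging C1 and C5 on the hydroxyl face) | CC1=CC[C@]23C[C@@]2([C@H](O)C1)[C@](O)(C(C)C)CC3
A2 | alternative 1 | bicyclic dienediol with the tetrasubstituted C1=C5 alkene | CC1=CCC2=C([C@H](O)C1)[C@](O)(C(C)C)CC2
A3 | alternative 2 | C4 tert-butyldimethylsilyl ether of the hydroazulene C6 ketone | CC1=CC[C@@]2(C)CC[C@@](O[Si](C)(C)C(C)(C)C)(C(C)C)[C@@H]2C(=O)C1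
A4 | alternative 2 | monocyclic cycloheptenone with the diazo group at C5 and the silyloxy side chain on C1 | CC1=CC[C@@](C)(CC[C@@H](O[Si](C)(C)C(C)(C)C)C(C)C)C(=[N+]=[N-])C(=O)C1
A5 | alternative 3 | bicyclic C8 ketone with C1=C5 alkene and C6 silyl ether | O=C1CCC2=C([C@@H](O[Si](C)(C)C(C)(C)C)C1)[C@](O[Si](CC)(CC)CC)(C(C)C)CC2
A6 | alternative 3 | ring A siloxydiene with exocyclic C1=C10 and C5=C6 alkenes | C=C1CC[C@@](O[Si](CC)(CC)CC)(C(C)C)/C1=C\O[Si](C)(C)C(C)(C)C
A7 | alternative 3 | 1,3-dibromopropan-2-one | BrCC(=O)CBr
A8 | alternative 3 | 2-oxidoallyl cation | [CH2+]C([O-])=C
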